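**Assumption:** (2E,6E,10E)-geranylgeraniol is taken as a purchasable bulk terpene alcohol. Macrocycles are named with cembrane numbering: C1 = lactone β-carbon, C14 = lactone carbinol carbon, C15/C16/C17 = lactone α-carbon/carbonyl/exocyclic methylene, C18–C20 = methyls on C4, C8, C12.

**Numbering convention:** compounds that supply skeleton carbons are numbered; all other atom-donating reagents are named with SMILES in their step.

## Retrosynthetic overview

1. 19 ⇐ 18 by reagent-controlled epoxidation of C3=C4 (oxirane formed last); 18 ⇐ 15 by a singlet-oxygen ene reaction at C7=C8, reduction and acetylation.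
2. 15 ⇐ 12 by α-methylenation of the lactone.
3. 12 ⇐ 11: the 14-membered ring is closed through the cyclase bond C1–C2. The farnesyl-type allyl terminus (as its radical) attacks the Δ1(15) olefin of the distal end, held as a butenolide so that C14 dictates C1.
4. 11 ⇐ 5 by organocatalytic α-oxygenation (sets C14), Z-olefination and lactonisation of the γ-hydroxy ester.
5. 5 ⇐ geranylgeraniol 1 by cleavage of the terminal olefin. Ring order: γ-lactone, then carbocycle, then oxirane.

## Route

Step 1
Reactants: 1 (2E,6E,10E)-geranylgeraniol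
Product: 2 (2E,6E,10E)-3,7,11,15-tetramethylhexadeca-2,6,10,14-tetraen-1-yl acetate
Conditions: Ac2O, pyridine, DMAP (cat.), CH2Cl2, 0 → 25 °C
Reagents that add atoms: acetic anhydride, CC(=O)OC(C)=O
Why: DMAP-catalysed acylation; the allylic acetate deactivates the 2,3-olefin toward the electrophilic bromination that follows.

Step 2
Reactants: 2 geranylgeranyl acetate
Product: 4 (2E,6E,10E)-13-(3,3-dimethyloxiran-2-yl)-3,7,11-trimethyltrideca-2,6,10-trien-1-ol, via bromohydrin acetate 3 (not isolated)
Conditions: NBS (1.1 equiv), THF–H2O, 0 °C; then K2CO3, MeOH, 25 °C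
Reagents that add atoms: water, O (epoxide oxygen); N-bromosuccinimide, O=C1CCC(=O)N1Br (bromine in 3 only)
Why: van Tamelen terminal bromohydrin formation (the coiled polyene in aqueous THF reacts at the terminal olefin, Markovnikov opening by water), then intramolecular Williamson closure to the epoxide with concurrent methanolysis of the acetate; the racemic centre is destroyed in step 3.

Step 3
Reactants: 4 14,15-epoxygeranylgeraniol
Product: 5 (4E,8E,12E)-14-hydroxy-4,8,12-trimethyltetradeca-4,8,12-trienal
Conditions: HIO4·2H2O (1.2 equiv), THF–Et2O, 0 °C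
Reagents that add atoms: none
Why: Periodic acid cleavage of the trisubstituted epoxide (via the diol, Malaprade-type glycol cleavage) gives the trisnor aldehyde and acetone without touching the trisubstituted olefins.

Step 4
Reactants: 5 hydroxy aldehyde; 6 ethyl 2-(diphenoxyphosphoryl)acetate (Ando reagent)
Product: 8 ethyl (2Z,4S,6E,10E,14E)-4-(anilinooxy)-16-hydroxy-6,10,14-trimethylhexadeca-2,6,10,14-tetraenoate, via aminooxy aldehyde 7 (not isolated)
Conditions: PhNO (1.0 equiv, slow addition), D-proline (20 mol %), MeCN, −20 °C; then cannulated into 6/NaH, THF, −78 → 0 °C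
Reagents that add atoms: nitrosobenzene, O=Nc1ccccc1
Why: Proline-catalysed O-selective nitroso aldol (α-aminoxylation, enamine catalysis) sets C14 as S (L-proline gives R, so D-proline is used; typically ≥95 % ee), and the labile aldehyde is trapped in the same flask by a Z-selective Ando–Horner–Wadsworth–Emmons olefination.

Step 5
Reactants: 8 aminooxy Z-enoate
Product: 10 (5S)-5-[(2E,6E,10E)-12-hydroxy-2,6,10-trimethyldodeca-2,6,10-trien-1-yl]furan-2(5H)-one, via hydroxy enoate 9 (not isolated)
Conditions: Zn dust, AcOH–THF (1:4), 25 → 40 °C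
Reagents that add atoms: none
Why: Reductive N–O cleavage frees the γ-hydroxyl, which lactonises onto the cis ester (closure of a γ-hydroxy acid derivative); the acidic medium leaves the butenolide γ-centre untouched.

Step 6
Reactants: 10 hydroxy butenolide
Product: 11 (5S)-5-[(2E,6E,10E)-12-bromo-2,6,10-trimethyldodeca-2,6,10-trien-1-yl]furan-2(5H)-one
Conditions: CBr4, PPh3, CH2Cl2, −20 °C; used at once
Reagents that add atoms: carbon tetrabromide, BrC(Br)(Br)Br
Why: Appel bromination (SN2 at the primary allylic carbinol) under neutral conditions keeps the olefin geometry and the base-sensitive γ-centre.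

Step 7
Reactants: 11 bromo butenolide
Product: 12 (1R,14S,3E,7E,11E)-17-norcembra-3,7,11-trien-16,14-olide
Conditions: Bu3SnH (1.3 equiv), AIBN (0.2 equiv), syringe pump over 12 h, PhH (2 mM), 80 °C
Reagents that add atoms: none
Why: Tin-hydride-mediated allylic radical macrocyclisation (Giese addition, 14-exo-trig, Pattenden type): the E-allyl radical adds through its primary terminus C2 to the butenolide β-carbon C1 on the face anti to the C13 substituent of C14, setting 1R trans to 14S, and the α-lactone radical is reduced by the stannane.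

Step 8
Reactants: 12 macrolactone
Product: 15 (1R,14S,3E,7E,11E)-cembra-3,7,11,15(17)-tetraen-16,14-olide, via Mannich base 13 (not isolated), via methiodide 14 (not isolated)
Conditions: LDA, THF, −78 °C; Me2N+=CH2 I−, −78 → 25 °C; MeI, MeOH, 25 °C; aq NaHCO3, CH2Cl2
Reagents that add atoms: Eschenmoser's salt, C=[N+](C)C.[I-]; iodomethane, CI (its methyl in 14 only)
Why: Lactone enolate Mannich reaction followed by quaternisation and E1cB elimination installs C17; C1 and C14 are not acidic and keep their configuration.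

Step 9
Reactants: 15 tetraene lactone
Product: 17 (1R,7S,14S,3E,11E)-7-hydroxycembra-3,8(19),11,15(17)-tetraen-16,14-olide, via hydroperoxide 16 (not isolated)
Conditions: O2, TPP (1 mol %), white LED, CH2Cl2, −20 °C, to ca. 70 % conversion; then PPh3, 0 °C; HPLC separation
Reagents that add atoms: oxygen, O=O
Why: Schenck ene reaction of singlet oxygen at C7=C8 (the olefin most remote from the lactone; C11=C12 is homoallylic to the lactone oxygen): O adds to C7 and H is taken from C19 on the more crowded side (cis effect), giving the 8(19)-methylene; attack on the outer face of the macrocycle is relied on for 7S (not secured a priori, see fallback), and PPh3 reduces the O–O bond with retention.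

Step 10
Reactants: 17 allylic alcohol
Product: 18 (1R,7S,14S,3E,11E)-7-acetoxycembra-3,8(19),11,15(17)-tetraen-16,14-olide
Conditions: Ac2O, pyridine, DMAP (cat.), CH2Cl2, 0 → 25 °C
Reagents that add atoms: acetic anhydride, CC(=O)OC(C)=O
Why: DMAP-catalysed acylation with retention at C7; the allylic acetate also deactivates the 8(19)-olefin for the last step.

Step 11
Reactants: 18 acetate
Product: 19 (1R,3S,4S,7S,14S,11E)-7-acetoxy-3,4-epoxycembra-8(19),11,15(17)-trien-16,14-olide
Conditions: ent-Shi ketone (L-fructose-derived, 1.5 equiv), Oxone, NaHCO3, Bu4NHSO4 (cat.), MeCN–DMM/aq Na2EDTA, pH 7.5–8, 0 °C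
Reagents that add atoms: Oxone (potassium peroxymonosulfate), [K+].[O-]S(=O)(=O)OO
Why: Shi asymmetric epoxidation (chiral dioxirane, spiro transition state): C3=C4 is the only remaining trisubstituted olefin with no allylic or homoallylic oxygen, and the ent-ketone delivers oxygen to the face giving 3S,4S (the D-fructose ketone gives R,R on E-trisubstituted olefins); the near-neutral protocol spares the α-methylene lactone and the acetate.

## Compound list

1 | (2E,6E,10E)-3,7,11,15-tetramethylhexadeca-2,6,10,14-tetraen-1-ol (geranylgeraniol) | OC/C=C(\C)CC/C=C(\C)CC/C=C(\C)CCC=C(C)C | starting material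
2 | (2E,6E,10E)-3,7,11,15-tetramethylhexadeca-2,6,10,14-tetraen-1-yl acetate | CC(=O)OC/C=C(\C)CC/C=C(\C)CC/C=C(\C)CCC=C(C)C | intermediate
3 | (2E,6E,10E)-14-bromo-15-hydroxy-3,7,11,15-tetramethylhexadeca-2,6,10-trien-1-yl acetate (racemic at C14) | CC(=O)OC/C=C(\C)CC/C=C(\C)CC/C=C(\C)CCC(Br)C(C)(C)O | intermediate (not isolated)
4 | (2E,6E,10E)-13-(3,3-dimethyloxiran-2-yl)-3,7,11-trimethyltrideca-2,6,10-trien-1-ol (racemic epoxide) | OC/C=C(\C)CC/C=C(\C)CC/C=C(\C)CCC1OC1(C)C | intermediate
5 | (4E,8E,12E)-14-hydroxy-4,8,12-trimethyltetradeca-4,8,12-trienal | OC/C=C(\C)CC/C=C(\C)CC/C=C(\C)CCC=O | intermediate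
6 | ethyl 2-(diphenoxyphosphoryl)acetate | CCOC(=O)CP(=O)(Oc1ccccc1)Oc1ccccc1 | starting material
7 | (2S,4E,8E,12E)-2-(anilinooxy)-14-hydroxy-4,8,12-trimethyltetradeca-4,8,12-trienal | OC/C=C(\C)CC/C=C(\C)CC/C=C(\C)C[C@H](ONc1ccccc1)C=O | intermediate (not isolated)
8 | ethyl (2Z,4S,6E,10E,14E)-4-(anilinooxy)-16-hydroxy-6,10,14-trimethylhexadeca-2,6,10,14-tetraenoate | OC/C=C(\C)CC/C=C(\C)CC/C=C(\C)C[C@H](ONc1ccccc1)/C=C\C(=O)OCC | intermediate
9 | ethyl (2Z,4S,6E,10E,14E)-4,16-dihydroxy-6,10,14-trimethylhexadeca-2,6,10,14-tetraenoate | OC/C=C(\C)CC/C=C(\C)CC/C=C(\C)C[C@H](O)/C=C\C(=O)OCC | intermediate (not isolated)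
10 | (5S)-5-[(2E,6E,10E)-12-hydroxy-2,6,10-trimethyldodeca-2,6,10-trien-1-yl]furan-2(5H)-one | OC/C=C(\C)CC/C=C(\C)CC/C=C(\C)C[C@@H]1OC(=O)C=C1 | intermediate
11 | (5S)-5-[(2E,6E,10E)-12-bromo-2,6,10-trimethyldodeca-2,6,10-trien-1-yl]furan-2(5H)-one | BrC/C=C(\C)CC/C=C(\C)CC/C=C(\C)C[C@@H]1OC(=O)C=C1 | intermediate
12 | (1R,14S,3E,7E,11E)-17-norcembra-3,7,11-trien-16,14-olide (trans-fused; = (3aR,15aS,5E,9E,13E)-6,10,14-trimethyl-3a,4,7,8,11,12,15,15a-octahydrocyclotetradeca[b]furan-2(3H)-one) | C1/C=C(\C)C[C@@H]2OC(=O)C[C@H]2C/C=C(\C)CC/C=C(\C)C1 | intermediate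
13 | 15-[(dimethylamino)methyl] derivative of 12 (C15 epimers) | C1/C=C(\C)C[C@@H]2OC(=O)C(CN(C)C)[C@H]2C/C=C(\C)CC/C=C(\C)C1 | intermediate (not isolated)
14 | 15-[(trimethylammonio)methyl] derivative of 12, iodide (C15 epimers) | C1/C=C(\C)C[C@@H]2OC(=O)C(C[N+](C)(C)C)[C@H]2C/C=C(\C)CC/C=C(\C)C1.[I-] | intermediate (not isolated)
15 | (1R,14S,3E,7E,11E)-cembra-3,7,11,15(17)-tetraen-16,14-olide | C1/C=C(\C)C[C@@H]2OC(=O)C(=C)[C@H]2C/C=C(\C)CC/C=C(\C)C1 | intermediate
16 | (1R,7S,14S,3E,11E)-7-hydroperoxycembra-3,8(19),11,15(17)-tetraen-16,14-olide | C=C1CC/C=C(\C)C[C@@H]2OC(=O)C(=C)[C@H]2C/C=C(\C)CC[C@@H]1OO | intermediate (not isolated)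
17 | (1R,7S,14S,3E,11E)-7-hydroxycembra-3,8(19),11,15(17)-tetraen-16,14-olide | C=C1CC/C=C(\C)C[C@@H]2OC(=O)C(=C)[C@H]2C/C=C(\C)CC[C@@H]1O | intermediate
18 | (1R,7S,14S,3E,11E)-7-acetoxycembra-3,8(19),11,15(17)-tetraen-16,14-olide | C=C1CC/C=C(\C)C[C@@H]2OC(=O)C(=C)[C@H]2C/C=C(\C)CC[C@@H]1OC(C)=O | intermediate
19 | (1R,3S,4S,7S,14S,11E)-7-acetoxy-3,4-epoxycembra-8(19),11,15(17)-trien-16,14-olide (CNP0152266.1) | C=C1CC/C=C(\C)C[C@@H]2OC(=O)C(=C)[C@H]2C[C@@H]2O[C@@]2(C)CC[C@@H]1OC(C)=O | target

## Step count and risk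

Total steps: 11. Longest linear sequence: 11 (from 1).

**Step 7 (macrocyclisation).** The allyl radical may be reduced before it cyclises, and the trans/cis ratio at C1 is not guaranteed because the directing substituent is also the tether. The fallback sets out from 11 and replaces the radical closure by a polar one. AgNO2 in Et2O converts the bromide into (5S)-5-[(2E,6E,10E)-2,6,10-trimethyl-12-nitrododeca-2,6,10-trien-1-yl]furan-2(5H)-one F1. Catalytic tetramethylguanidine in MeCN at high dilution closes the ring by a nitronate Michael addition to the butenolide, too weakly basic to touch the γ-proton and anti to the C14 substituent. This gives 2-nitro-17-norcembra-3,7,11-trien-16,14-olide F2 (trans ring fusion as in 12, both C2 epimers). Ono denitration (Bu3SnH, AIBN, toluene, 110 °C) removes the allylic nitro group and the route is rejoined at 12.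

**Step 9 (photooxygenation).** C3=C4 competes with C7=C8, the tertiary 8-hydroperoxide is a regioisomeric by-product, and the face of attack at C7 is under substrate control only; a realistic yield of 17 is 20–30 %. The fallback sets out from 15 and makes the C7 configuration reagent-controlled. The ene reaction and PPh3 reduction are run as in step 9, but the epimers are not separated. The (1R,7R,14S)-7-hydroperoxycembra-3,8(19),11,15(17)-tetraen-16,14-olide F3 and its reduction product (1R,7R,14S)-7-hydroxycembra-3,8(19),11,15(17)-tetraen-16,14-olide F4 are carried together with 17 into a Dess–Martin oxidation. Both epimers converge on (1R,14S)-7-oxocembra-3,8(19),11,15(17)-tetraen-16,14-olide F5. Reduction with (R)-Me-CBS and catecholborane (toluene, −78 °C, the alkenyl group acting as the large substituent) gives the 7S alcohol, and the route is rejoined at 17.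

**Step 11 (epoxidation).** Reagent control by the Shi ketone may be overridden by the facial bias of the macrocycle, and C11=C12 is only moderately less reactive than C3=C4. The fallback sets out from 18 and places the oxygen by anti addition instead of direct oxygen transfer, so that it ends up on the face opposite to the one an electrophile attacks. NBS in aqueous THF at 0 °C forms the bromonium ion on the exposed face of C3=C4, and water opens it at C4 from the other side. This gives (1R,3R,4S,7S,14S)-7-acetoxy-3-bromo-4-hydroxycembra-8(19),11,15(17)-trien-16,14-olide F6. Anhydrous K2CO3 in acetone closes it with inversion at C3, and the route is rejoined at 19.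

## Further compounds

F1 | step 7 | (5S)-5-[(2E,6E,10E)-2,6,10-trimethyl-12-nitrododeca-2,6,10-trien-1-yl]furan-2(5H)-one | [O-][N+](=O)C/C=C(\C)CC/C=C(\C)CC/C=C(\C)C[C@@H]1OC(=O)C=C1
F2 | step 7 | 2-nitro-17-norcembra-3,7,11-trien-16,14-olide (ring fusion as in 12, both C2 epimers) | C1/C=C(\C)C[C@@H]2OC(=O)C[C@H]2C([N+](=O)[O-])/C=C(\C)CC/C=C(\C)C1
F3 | step 9 | (1R,7R,14S)-7-hydroperoxycembra-3,8(19),11,15(17)-tetraen-16,14-olide | C=C1CC/C=C(\C)C[C@@H]2OC(=O)C(=C)[C@H]2C/C=C(\C)CC[C@H]1OO
F4 | step 9 | (1R,7R,14S)-7-hydroxycembra-3,8(19),11,15(17)-tetraen-16,14-olide | C=C1CC/C=C(\C)C[C@@H]2OC(=O)C(=C)[C@H]2C/C=C(\C)CC[C@H]1O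
F5 | step 9 | (1R,14S)-7-oxocembra-3,8(19),11,15(17)-tetraen-16,14-olide | C=C1CC/C=C(\C)C[C@@H]2OC(=O)C(=C)[C@H]2C/C=C(\C)CCC1=O
F6 | step 11 | (1R,3R,4S,7S,14S)-7-acetoxy-3-bromo-4-hydroxycembra-8(19),11,15(17)-trien-16,14-olide | C=C1CC/C=C(\C)C[C@@H]2OC(=O)C(=C)[C@H]2C[C@@H](Br)[C@](O)(C)CC[C@@H]1OC(C)=O
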